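**Plan**

1. Retrosynthesis: the three CH2OH groups and the free phenol go back to three methyl esters and an aryl pivalate (one hydride reduction), and the aryl–CH= bond of the propenol arm is cut (Heck).
2. In each 2-aryl-2,3-dihydrobenzofuran the C3–C3a bond is cut and C3a is re-joined to the ester carbon, which unfolds the five-membered ring into a 2-arylchroman-4-one; each flavanone C2–aryl bond is then cut to an arylboronic acid plus the same 6-bromo-8-methoxychromone.
3. Enabling feature: in each dihydrofuran ring (O1–C2–C3–C3a–C7a), C3 carries an exocyclic oxidised carbon next to the ring-fusion carbon C3a. That carbon is the former C4 carbonyl of a pyranone ring, and a 1,2-shift of the aryl carbon from C4 to C3 extrudes it.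
4. Forward: chromone → asymmetric conjugate addition of the guaiacyl unit → oxidative ring contraction (guaiacyl-bearing dihydrofuran, formed first) → Br to B(OH)2 → second conjugate addition to the same chromone → second ring contraction (inner dihydrofuran) → Heck → global reduction.
5. Stereochemistry: C2 and C2′ are set by catalyst control (Pd/(S)-t-BuPyOx, R each time); C3 and C3′ are relayed from them, trans, in the ring contractions; the E-alkene comes from the Heck reaction.

Key step: step 5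

Remarks on the chemistry: the sense of induction of (S)-t-BuPyOx with chromones is assumed to parallel that with cyclic enones (2R flavanone); if it proved opposite, the (R)-ligand would be used in steps 4 and 7. Primed locants refer to the second (inner) benzopyran or benzofuran unit. The 3R descriptor of the esters becomes 3S in the alcohols only through the CIP priorities, with no change in space.

**Route**

Step 1
Reactants: 1 1-(2-hydroxy-3-methoxyphenyl)ethan-1-one
Product: 2 1-(5-bromo-2-hydroxy-3-methoxyphenyl)ethan-1-one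
Conditions: NBS (1.05 equiv), MeCN, 0 °C to rt
Reagents that add atoms: N-bromosuccinimide, O=C1CCC(=O)N1Br
Why: Electrophilic aromatic bromination; the phenol directs to its only free para position (C5), which is also meta to the deactivating acetyl group.

Step 2
Reactants: 2 1-(5-bromo-2-hydroxy-3-methoxyphenyl)ethan-1-one
Product: 4 6-bromo-8-methoxy-4H-chromen-4-one, via enaminone 3 (not isolated)
Conditions: Me2NCH(OMe)2 (2 equiv), toluene, 100 °C; then conc. HCl, CH2Cl2, rt
Reagents that add atoms: N,N-dimethylformamide dimethyl acetal, COC(OC)N(C)C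
Why: Enaminone condensation of the methyl ketone followed by acid-mediated addition–elimination of the phenol (6-endo), the standard chromone synthesis from 2′-hydroxyacetophenones.

Step 3
Reactants: 5 (4-hydroxy-3-methoxyphenyl)boronic acid
Product: 6 [3-methoxy-4-(pivaloyloxy)phenyl]boronic acid
Conditions: PivCl (1.1 equiv), pyridine, CH2Cl2, 0 °C to rt; 1 M HCl work-up
Reagents that add atoms: pivaloyl chloride, CC(C)(C)C(=O)Cl
Why: O-acylation of the phenol (any B–O acylation is undone on aqueous work-up); the pivalate should survive acid and oxidant, lowers the migratory aptitude of the guaiacyl ring in step 5, and falls off in the final hydride reduction.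

Step 4
Reactants: 4 6-bromo-8-methoxy-4H-chromen-4-one; 6 [3-methoxy-4-(pivaloyloxy)phenyl]boronic acid
Product: 7 4-[(2R)-6-bromo-8-methoxy-4-oxo-3,4-dihydro-2H-chromen-2-yl]-2-methoxyphenyl pivalate
Conditions: 6 (2 equiv), Pd(OCOCF3)2 (5 mol%), (S)-t-BuPyOx (6 mol%), NH4PF6 (30 mol%), H2O (5 equiv), ClCH2CH2Cl, 60 °C
Reagents that add atoms: none
Why: Pd(II)/pyridine-oxazoline-catalysed asymmetric conjugate addition of an arylboronic acid to a chromone (aryl–Pd insertion into C2=C3, protonolysis of the Pd enolate); the ligand sets C2 (R expected), the mildly acidic medium should prevent retro-oxa-Michael racemisation, and the aryl bromide is inert to Pd(II).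

Step 5
Reactants: 7 4-[(2R)-6-bromo-8-methoxy-4-oxo-3,4-dihydro-2H-chromen-2-yl]-2-methoxyphenyl pivalate
Product: 10 methyl (2R,3R)-5-bromo-7-methoxy-2-[3-methoxy-4-(pivaloyloxy)phenyl]-2,3-dihydro-1-benzofuran-3-carboxylate, via enol ether 8 (not isolated), via iodanyl ketal 9 (not isolated)
Conditions: PhI(OAc)2 (1.2 equiv), conc. H2SO4 (1 equiv), HC(OMe)3, rt; aq. NaHCO3
Reagents that add atoms: trimethyl orthoformate, COC(OC)OC; water, O
Why: Acid and orthoformate turn the ketone into enol ether 8, PhI(OAc)+ adds to C3 anti to the C2 aryl group while methanol caps C4, and in the resulting trans-diequatorial iodanyl ketal 9 the ring bond C4–C4a lies antiperiplanar to C3–I, so the aryl carbon C4a shifts from C4 to C3 as iodobenzene leaves and C4 is extruded as a dimethoxycarbenium ion that collapses to the methyl ester. The closest known reaction type is the hypervalent-iodine (or thallium(III)) oxidative rearrangement of flavanones in trimethyl orthoformate to methyl trans-2-aryl-2,3-dihydrobenzofuran-3-carboxylates, a 1,2-aryl shift of an α-functionalised aryl ketal. The dihydrofuran ring (O1–C2–C3–C3a–C7a) is closed by formation of the C3–C3a bond in a 1,2-shift through a bridged phenonium-type transition state (formally a 3-exo-tet attack of C4a on C3), i.e. a six-to-five ring contraction in which only C4 leaves the ring. The new stereocentre C3 is set by substrate control from C2: anti addition of iodine followed by inversion at C3 places the ester trans to the aryl group (3R), which is also the thermodynamic arrangement, and C2 is not touched, so the enantiopurity from step 4 should be carried over. The step needs migration of C4a in preference to a 2→3 shift of the C2 aryl group (isoflavone pathway) and to elimination (flavone); this is secured by the ring oxygen O1 ortho to C4a, which stabilises the bridged cation, by the two methoxy groups that stabilise the cation left at C4, and by the pivaloyloxy group, which deactivates the guaiacyl ring.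

Step 6
Reactants: 10 methyl (2R,3R)-5-bromo-7-methoxy-2-[3-methoxy-4-(pivaloyloxy)phenyl]-2,3-dihydro-1-benzofuran-3-carboxylate
Product: 11 [(2R,3R)-7-methoxy-3-(methoxycarbonyl)-2-[3-methoxy-4-(pivaloyloxy)phenyl]-2,3-dihydro-1-benzofuran-5-yl]boronic acid
Conditions: B2(OH)4 (3 equiv), XPhos Pd G2 (2 mol%), XPhos (4 mol%), KOAc (3 equiv), EtOH, 80 °C
Reagents that add atoms: tetrahydroxydiboron, OB(O)B(O)O
Why: Miyaura-type Pd(0) borylation of the aryl bromide with tetrahydroxydiboron should give the free boronic acid directly; KOAc is too weak a base to open the β-aryloxy ester or cleave the pivalate, and any C3 epimerisation could only return the trans isomer.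

Step 7
Reactants: 11 [(2R,3R)-7-methoxy-3-(methoxycarbonyl)-2-[3-methoxy-4-(pivaloyloxy)phenyl]-2,3-dihydro-1-benzofuran-5-yl]boronic acid; 4 6-bromo-8-methoxy-4H-chromen-4-one
Product: 12 methyl (2R,3R)-5-[(2R)-6-bromo-8-methoxy-4-oxo-3,4-dihydro-2H-chromen-2-yl]-7-methoxy-2-[3-methoxy-4-(pivaloyloxy)phenyl]-2,3-dihydro-1-benzofuran-3-carboxylate
Conditions: 4 (1.5 equiv), Pd(OCOCF3)2 (10 mol%), (S)-t-BuPyOx (12 mol%), NH4PF6 (30 mol%), H2O (5 equiv), ClCH2CH2Cl, 60 °C
Reagents that add atoms: none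
Why: The same Pd(II)/PyOx asymmetric conjugate addition as in step 4; the new centre C2′ (R) is set by the catalyst, the existing centres being remote from the reacting carbon.

Step 8
Reactants: 12 methyl (2R,3R)-5-[(2R)-6-bromo-8-methoxy-4-oxo-3,4-dihydro-2H-chromen-2-yl]-7-methoxy-2-[3-methoxy-4-(pivaloyloxy)phenyl]-2,3-dihydro-1-benzofuran-3-carboxylate
Product: 15 methyl (2R,3R)-5-[(2R,3R)-5-bromo-7-methoxy-3-(methoxycarbonyl)-2,3-dihydro-1-benzofuran-2-yl]-7-methoxy-2-[3-methoxy-4-(pivaloyloxy)phenyl]-2,3-dihydro-1-benzofuran-3-carboxylate, via enol ether 13 (not isolated), via iodanyl ketal 14 (not isolated)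
Conditions: PhI(OAc)2 (1.2 equiv), conc. H2SO4 (1 equiv), HC(OMe)3, rt; aq. NaHCO3
Reagents that add atoms: trimethyl orthoformate, COC(OC)OC; water, O
Why: Second oxidative ring contraction of a flavanone by the mechanism of step 5 (enol ether 13, anti iodination to 14, 1,2-shift of C4a′ with inversion); C3′ is set trans to the C2′ aryl group by relay from C2′, and the pivaloyloxy-deactivated aryl group on the first dihydrofuran should keep its benzylic C2–O bond intact in the acid.

Step 9
Reactants: 15 methyl (2R,3R)-5-[(2R,3R)-5-bromo-7-methoxy-3-(methoxycarbonyl)-2,3-dihydro-1-benzofuran-2-yl]-7-methoxy-2-[3-methoxy-4-(pivaloyloxy)phenyl]-2,3-dihydro-1-benzofuran-3-carboxylate; 16 methyl acrylate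
Product: 17 methyl (2R,3R)-7-methoxy-5-[(2R,3R)-7-methoxy-3-(methoxycarbonyl)-5-[(E)-3-methoxy-3-oxoprop-1-en-1-yl]-2,3-dihydro-1-benzofuran-2-yl]-2-[3-methoxy-4-(pivaloyloxy)phenyl]-2,3-dihydro-1-benzofuran-3-carboxylate
Conditions: 16 (3 equiv), Pd(OAc)2 (5 mol%), P(o-tol)3 (10 mol%), Et3N, DMF, 100 °C
Reagents that add atoms: none
Why: Mizoroki–Heck reaction at the only C–Br bond; syn carbopalladation at the acrylate β-carbon and syn β-hydride elimination should give the E-cinnamate.

Step 10
Reactants: 17 methyl (2R,3R)-7-methoxy-5-[(2R,3R)-7-methoxy-3-(methoxycarbonyl)-5-[(E)-3-methoxy-3-oxoprop-1-en-1-yl]-2,3-dihydro-1-benzofuran-2-yl]-2-[3-methoxy-4-(pivaloyloxy)phenyl]-2,3-dihydro-1-benzofuran-3-carboxylate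
Product: 18 4-[(2R,3S)-3-(hydroxymethyl)-5-[(2R,3S)-3-(hydroxymethyl)-5-[(E)-3-hydroxyprop-1-en-1-yl]-7-methoxy-2,3-dihydro-1-benzofuran-2-yl]-7-methoxy-2,3-dihydro-1-benzofuran-2-yl]-2-methoxyphenol
Conditions: DIBAL-H (12 equiv), CH2Cl2, −78 to 0 °C; aq. Rochelle salt
Reagents that add atoms: none
Why: DIBAL-H should reduce the two saturated methyl esters and the cinnamate (1,2-reduction) to primary alcohols and cleave the aryl pivalate reductively in the same operation; no stereocentre is touched.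

**Compound list**

1 | 1-(2-hydroxy-3-methoxyphenyl)ethan-1-one | CC(=O)c1cccc(OC)c1O | starting material
2 | 1-(5-bromo-2-hydroxy-3-methoxyphenyl)ethan-1-one | CC(=O)c1cc(Br)cc(OC)c1O | intermediate
3 | (E)-1-(5-bromo-2-hydroxy-3-methoxyphenyl)-3-(dimethylamino)prop-2-en-1-one | CN(C)/C=C/C(=O)c1cc(Br)cc(OC)c1O | intermediate
4 | 6-bromo-8-methoxy-4H-chromen-4-one | O=c1ccoc2c(OC)cc(Br)cc12 | intermediate
5 | (4-hydroxy-3-methoxyphenyl)boronic acid | COc1cc(B(O)O)ccc1O | starting material
6 | [3-methoxy-4-(pivaloyloxy)phenyl]boronic acid | COc1cc(B(O)O)ccc1OC(=O)C(C)(C)C | intermediate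
7 | 4-[(2R)-6-bromo-8-methoxy-4-oxo-3,4-dihydro-2H-chromen-2-yl]-2-methoxyphenyl pivalate | COc1cc([C@@H]2Oc3c(OC)cc(Br)cc3C(=O)C2)ccc1OC(=O)C(C)(C)C | intermediate
8 | 4-[(2R)-6-bromo-4,8-dimethoxy-2H-chromen-2-yl]-2-methoxyphenyl pivalate | COc1cc([C@@H]2Oc3c(OC)cc(Br)cc3C(OC)=C2)ccc1OC(=O)C(C)(C)C | intermediate
9 | 4-[(2S,3S)-3-[acetoxy(phenyl)-λ3-iodanyl]-6-bromo-4,4,8-trimethoxy-3,4-dihydro-2H-chromen-2-yl]-2-methoxyphenyl pivalate (aryl and iodine trans) | COc1cc([C@@H]2Oc3c(OC)cc(Br)cc3C(OC)(OC)[C@H]2I(OC(C)=O)c2ccccc2)ccc1OC(=O)C(C)(C)C | intermediate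
10 | methyl (2R,3R)-5-bromo-7-methoxy-2-[3-methoxy-4-(pivaloyloxy)phenyl]-2,3-dihydro-1-benzofuran-3-carboxylate (2,3-trans) | COc1cc([C@@H]2Oc3c(OC)cc(Br)cc3[C@H]2C(=O)OC)ccc1OC(=O)C(C)(C)C | intermediate
11 | [(2R,3R)-7-methoxy-3-(methoxycarbonyl)-2-[3-methoxy-4-(pivaloyloxy)phenyl]-2,3-dihydro-1-benzofuran-5-yl]boronic acid | COc1cc([C@@H]2Oc3c(OC)cc(B(O)O)cc3[C@H]2C(=O)OC)ccc1OC(=O)C(C)(C)C | intermediate
12 | methyl (2R,3R)-5-[(2R)-6-bromo-8-methoxy-4-oxo-3,4-dihydro-2H-chromen-2-yl]-7-methoxy-2-[3-methoxy-4-(pivaloyloxy)phenyl]-2,3-dihydro-1-benzofuran-3-carboxylate | COc1cc([C@@H]2Oc3c(OC)cc([C@@H]4Oc5c(OC)cc(Br)cc5C(=O)C4)cc3[C@H]2C(=O)OC)ccc1OC(=O)C(C)(C)C | intermediate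
13 | methyl (2R,3R)-5-[(2R)-6-bromo-4,8-dimethoxy-2H-chromen-2-yl]-7-methoxy-2-[3-methoxy-4-(pivaloyloxy)phenyl]-2,3-dihydro-1-benzofuran-3-carboxylate | COc1cc([C@@H]2Oc3c(OC)cc([C@@H]4Oc5c(OC)cc(Br)cc5C(OC)=C4)cc3[C@H]2C(=O)OC)ccc1OC(=O)C(C)(C)C | intermediate
14 | methyl (2R,3R)-5-[(2S,3S)-3-[acetoxy(phenyl)-λ3-iodanyl]-6-bromo-4,4,8-trimethoxy-3,4-dihydro-2H-chromen-2-yl]-7-methoxy-2-[3-methoxy-4-(pivaloyloxy)phenyl]-2,3-dihydro-1-benzofuran-3-carboxylate (aryl and iodine trans) | COc1cc([C@@H]2Oc3c(OC)cc([C@@H]4Oc5c(OC)cc(Br)cc5C(OC)(OC)[C@H]4I(OC(C)=O)c4ccccc4)cc3[C@H]2C(=O)OC)ccc1OC(=O)C(C)(C)C | intermediate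
15 | methyl (2R,3R)-5-[(2R,3R)-5-bromo-7-methoxy-3-(methoxycarbonyl)-2,3-dihydro-1-benzofuran-2-yl]-7-methoxy-2-[3-methoxy-4-(pivaloyloxy)phenyl]-2,3-dihydro-1-benzofuran-3-carboxylate | COc1cc([C@@H]2Oc3c(OC)cc([C@@H]4Oc5c(OC)cc(Br)cc5[C@H]4C(=O)OC)cc3[C@H]2C(=O)OC)ccc1OC(=O)C(C)(C)C | intermediate
16 | methyl acrylate | C=CC(=O)OC | starting material
17 | methyl (2R,3R)-7-methoxy-5-[(2R,3R)-7-methoxy-3-(methoxycarbonyl)-5-[(E)-3-methoxy-3-oxoprop-1-en-1-yl]-2,3-dihydro-1-benzofuran-2-yl]-2-[3-methoxy-4-(pivaloyloxy)phenyl]-2,3-dihydro-1-benzofuran-3-carboxylate | COc1cc([C@@H]2Oc3c(OC)cc([C@@H]4Oc5c(OC)cc(/C=C/C(=O)OC)cc5[C@H]4C(=O)OC)cc3[C@H]2C(=O)OC)ccc1OC(=O)C(C)(C)C | intermediate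
18 | 4-[(2R,3S)-3-(hydroxymethyl)-5-[(2R,3S)-3-(hydroxymethyl)-5-[(E)-3-hydroxyprop-1-en-1-yl]-7-methoxy-2,3-dihydro-1-benzofuran-2-yl]-7-methoxy-2,3-dihydro-1-benzofuran-2-yl]-2-methoxyphenol | COc1cc([C@@H]2Oc3c(OC)cc([C@@H]4Oc5c(OC)cc(/C=C/CO)cc5[C@H]4CO)cc3[C@H]2CO)ccc1O | target

**Summary**

Total step count: 10. Longest linear sequence: 9 steps (1, 2, 4, 5, 6, 7, 8, 9, 10, from compound 1); step 3 is a one-step branch.

**Steps most likely to fail**

Step 8 (second ring contraction). The aryl group on C2′ is now an electron-rich para-alkoxyphenyl ring, so its 2→3 shift (isoflavone pathway) may compete with migration of the ring carbon. The iodane may also eliminate to a flavone, and the acid may ionise the benzylic C2–O bond of the first dihydrofuran. The fallback moves the contraction to a carbene manifold in which only the carbonyl-bound aryl carbon can migrate. From 12, condensation with DMF-DMA (toluene, 90 °C) should give methyl (2R,3R)-5-[(2S)-6-bromo-3-[(dimethylamino)methylidene]-8-methoxy-4-oxo-3,4-dihydro-2H-chromen-2-yl]-7-methoxy-2-[3-methoxy-4-(pivaloyloxy)phenyl]-2,3-dihydro-1-benzofuran-3-carboxylate F1. Tosyl azide (CH2Cl2, rt) should convert it, by cycloaddition and cycloreversion without added base, into the 3′-diazo-4′-ketone F2. Irradiation (λ > 300 nm, MeOH, 0 °C) should bring about the Wolff rearrangement with capture by methanol, giving 15 mixed with its cis 3′-epimer F3. DBU (toluene, rt) should equilibrate the cis 3′-epimer F3 to the trans isomer, so the route is rejoined at 15.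

Step 7 (second conjugate addition). Protodeboronation of the electron-rich, valuable boronic acid 11 may outpace transmetalation, and a mismatch between catalyst and the existing centres may lower facial selectivity. The fallback builds the flavanone from a chalcone instead. From 10, Pd-catalysed reductive carbonylation (Pd(OAc)2, di(1-adamantyl)-n-butylphosphine, TMEDA, CO/H2, toluene, 100 °C) should give methyl (2R,3R)-5-formyl-7-methoxy-2-[3-methoxy-4-(pivaloyloxy)phenyl]-2,3-dihydro-1-benzofuran-3-carboxylate F4. A base-free Claisen–Schmidt condensation with ketone 2 (BF3·OEt2, dioxane, rt) should give the 2′-hydroxychalcone F5. Oxa-Michael cyclisation (NaOAc, EtOH, reflux) should give 12 together with its C2′ epimer F6. These are diastereomers and should be separable by chromatography, and the C2′ epimer F6 can be re-equilibrated through the chalcone; the route is rejoined at 12.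

Step 5 (key ring contraction). Oxidant and strong acid act together: the iodane may eliminate to the flavone, ketalisation may stay incomplete, and acid methanolysis of the pivalate would expose a phenol to the oxidant. The fallback separates halogenation from migration and makes the shift non-oxidative. From 7, ketalisation and bromination in one pot (HC(OMe)3, MeOH, TsOH cat.; then pyridinium tribromide, 0 °C) should give 4-[(2S,3S)-3,6-dibromo-4,4,8-trimethoxy-3,4-dihydro-2H-chromen-2-yl]-2-methoxyphenyl pivalate F7, with the C3 bromine trans to the aryl group. Catalytic ZnBr2 (toluene, 90 °C) should then trigger the known Lewis-acid 1,2-aryl shift of an α-bromo aryl ketal to the α-aryl ester, again with inversion at C3, rejoining the route at 10.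

**Further compounds**

F1 | step 8 | methyl (2R,3R)-5-[(2S)-6-bromo-3-[(dimethylamino)methylidene]-8-methoxy-4-oxo-3,4-dihydro-2H-chromen-2-yl]-7-methoxy-2-[3-methoxy-4-(pivaloyloxy)phenyl]-2,3-dihydro-1-benzofuran-3-carboxylate | COc1cc([C@@H]2Oc3c(OC)cc([C@@H]4Oc5c(OC)cc(Br)cc5C(=O)C4=CN(C)C)cc3[C@H]2C(=O)OC)ccc1OC(=O)C(C)(C)C
F2 | step 8 | methyl (2R,3R)-5-[(2S)-6-bromo-3-diazo-8-methoxy-4-oxo-3,4-dihydro-2H-chromen-2-yl]-7-methoxy-2-[3-methoxy-4-(pivaloyloxy)phenyl]-2,3-dihydro-1-benzofuran-3-carboxylate | COc1cc([C@@H]2Oc3c(OC)cc([C@@H]4Oc5c(OC)cc(Br)cc5C(=O)C4=[N+]=[N-])cc3[C@H]2C(=O)OC)ccc1OC(=O)C(C)(C)C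
F3 | step 8 | methyl (2R,3R)-5-[(2R,3S)-5-bromo-7-methoxy-3-(methoxycarbonyl)-2,3-dihydro-1-benzofuran-2-yl]-7-methoxy-2-[3-methoxy-4-(pivaloyloxy)phenyl]-2,3-dihydro-1-benzofuran-3-carboxylate (cis 3′-epimer of 15) | COc1cc([C@@H]2Oc3c(OC)cc([C@@H]4Oc5c(OC)cc(Br)cc5[C@@H]4C(=O)OC)cc3[C@H]2C(=O)OC)ccc1OC(=O)C(C)(C)C
F4 | step 7 | methyl (2R,3R)-5-formyl-7-methoxy-2-[3-methoxy-4-(pivaloyloxy)phenyl]-2,3-dihydro-1-benzofuran-3-carboxylate | COc1cc([C@@H]2Oc3c(OC)cc(C=O)cc3[C@H]2C(=O)OC)ccc1OC(=O)C(C)(C)C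
F5 | step 7 | methyl (2R,3R)-5-[(E)-3-(5-bromo-2-hydroxy-3-methoxyphenyl)-3-oxoprop-1-en-1-yl]-7-methoxy-2-[3-methoxy-4-(pivaloyloxy)phenyl]-2,3-dihydro-1-benzofuran-3-carboxylate | COc1cc([C@@H]2Oc3c(OC)cc(/C=C/C(=O)c4cc(Br)cc(OC)c4O)cc3[C@H]2C(=O)OC)ccc1OC(=O)C(C)(C)C
F6 | step 7 | methyl (2R,3R)-5-[(2S)-6-bromo-8-methoxy-4-oxo-3,4-dihydro-2H-chromen-2-yl]-7-methoxy-2-[3-methoxy-4-(pivaloyloxy)phenyl]-2,3-dihydro-1-benzofuran-3-carboxylate (C2′ epimer of 12) | COc1cc([C@@H]2Oc3c(OC)cc([C@H]4Oc5c(OC)cc(Br)cc5C(=O)C4)cc3[C@H]2C(=O)OC)ccc1OC(=O)C(C)(C)C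
F7 | step 5 | 4-[(2S,3S)-3,6-dibromo-4,4,8-trimethoxy-3,4-dihydro-2H-chromen-2-yl]-2-methoxyphenyl pivalate (aryl and C3 bromine trans) | COc1cc([C@@H]2Oc3c(OC)cc(Br)cc3C(OC)(OC)[C@H]2Br)ccc1OC(=O)C(C)(C)C
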